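**Retrosynthetic overview**
1. Ring C (the chroman) is opened at O1–C2 (Mitsunobu etherification) and at C3–C4 (Evans alkylation of a ring-B arylacetyl imide with a ring-A benzyl bromide); the alkylation sets the only stereocentre.
2. Ring B and its fused 2,2-dimethylpyran are not built on a resorcinol but from the 4-pyranone ring of maltol: pyranone C2, C3, C4, C5, C6 and the carbon of the 2-CH2 group become C2', C3', C4', C5', C6' and C1' of ring B.
3. The feature that allows this: ring B carries oxygen on C2' and C4' (meta), hydrogen on C5' and C6', and carbon on C1' and C3', which is the pattern of a 2-alkyl-3-alkenyl-4-pyranone; the cis C3=C4 double bond of the pyran ring holds the C2 carbinol oxygen over the pyranone carbon that becomes C2'.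
4. Order of ring formation: pyran ring and benzene ring B together in one operation (step 5, through a 4-silyloxypyrylium salt that is opened and reclosed); ring A is bought; ring C is closed in step 16.

Key step: step 5

Remark: ring-B locants in the compound names follow 2H-chromene numbering (O1, C2, C3, C4, C4a, C5 to C8, C8a); compounds 1, 3, 5, 16, 19 and 21 are taken as purchased.

**Route**

Step 1
Reactants: 1 maltol (3-hydroxy-2-methyl-4H-pyran-4-one)
Product: 2 2-methyl-4-oxo-4H-pyran-3-yl trifluoromethanesulfonate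
Conditions: Tf2O, pyridine, CH2Cl2, −10 °C
Reagents that add atoms: trifluoromethanesulfonic anhydride, O=S(=O)(OS(=O)(=O)C(F)(F)F)C(F)(F)F
Why: O-sulfonylation of the enolic 3-hydroxyl should give the enol triflate, a standard electrophile for palladium cross-coupling.

Step 2
Reactants: 2 2-methyl-4-oxo-4H-pyran-3-yl trifluoromethanesulfonate; 3 2-methylbut-3-yn-2-ol
Product: 4 3-(3-hydroxy-3-methylbut-1-yn-1-yl)-2-methyl-4H-pyran-4-one
Conditions: PdCl2(PPh3)2 (3 mol %), CuI (5 mol %), Et3N, DMF, rt to 40 °C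
Reagents that add atoms: none
Why: Sonogashira coupling of the electron-poor enol triflate with the terminal alkyne should install the five-carbon side chain at C3, the free tertiary alcohol being tolerated.

Step 3
Reactants: 4 3-(3-hydroxy-3-methylbut-1-yn-1-yl)-2-methyl-4H-pyran-4-one; 5 methyl bromoacetate
Product: 7 methyl 3-[3-(3-hydroxy-3-methylbut-1-yn-1-yl)-4-oxo-4H-pyran-2-yl]propanoate, via dilithium alkoxide dienolate 6 (not isolated)
Conditions: LiN(SiMe3)2 (2.2 equiv), THF, −78 °C; then 5, −78 to −30 °C; H2O quench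
Reagents that add atoms: none
Why: The 2-methyl group of a 4-pyranone is vinylogously acidic, so the base should give the alkoxide/lateral dienolate 6, whose exocyclic carbon is alkylated by the bromo ester (lateral alkylation of a 2-methyl-4-pyranone) while the lithium tert-alkoxide stays inert at low temperature.

Step 4
Reactants: 7 methyl 3-[3-(3-hydroxy-3-methylbut-1-yn-1-yl)-4-oxo-4H-pyran-2-yl]propanoate
Product: 8 methyl 3-{3-[(1Z)-3-hydroxy-3-methylbut-1-en-1-yl]-4-oxo-4H-pyran-2-yl}propanoate
Conditions: H2 (1 atm), Pd/CaCO3 poisoned with Pb(OAc)2, quinoline, EtOAc, rt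
Reagents that add atoms: none
Why: Lindlar semi-hydrogenation adds hydrogen syn and should give only the (Z)-alkene that places the carbinol oxygen over C2 of the pyranone, without reducing the pyranone double bonds.

Step 5
Reactants: 8 methyl 3-{3-[(1Z)-3-hydroxy-3-methylbut-1-en-1-yl]-4-oxo-4H-pyran-2-yl}propanoate
Product: 14 methyl 2-[2,2-dimethyl-5-(triisopropylsilyloxy)-2H-chromen-8-yl]acetate, via silyloxypyrylium triflate 9 (not isolated), via bicyclic ketal 10 (not isolated), via ring-opened dienal 11 (not isolated), via silyl trienol ether 12 (not isolated), via dihydrochromene 13 (not isolated)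
Conditions: iPr3SiOTf (2.5 equiv), 2,6-lutidine (3.5 equiv), ClCH2CH2Cl, −20 °C to 70 °C; aqueous NaHCO3 work-up
Reagents that add atoms: triisopropylsilyl trifluoromethanesulfonate, CC(C)[Si](OS(=O)(=O)C(F)(F)F)(C(C)C)C(C)C
Why: Proposed new method: the silyl triflate should silylate the strongly basic pyranone carbonyl to give the 4-silyloxypyrylium salt 9, the tertiary hydroxyl held by the (Z)-alkene adds to its C2 (6-endo-trig conjugate addition, which forms the O–C bond and closes the pyran ring) to give ketal 10, the 2H-pyran half of 10 opens electrocyclically to the cis-dienal 11, soft enolisation at the former 2-methylene gives the silyl trienol ether 12, disrotatory 6π-electrocyclisation closes the carbocycle to 13, and loss of triisopropylsilanol aromatises 13 to 14. The closest known reaction type is the ring-opening/ring-closure conversion of 2-alkylpyrylium salts into benzenes by nucleophiles (anilines with secondary amines, phenols with hydroxide), combined with silyl-triflate-promoted nucleophilic addition to C2 of 4-pyranones. No stereocentre remains in 14, and those of 10 and 13 are transient and racemic. The step needs regioselectivity between the two oxygens that end up on ring B and chemoselective silylation of the carbonyl over the alcohol: the tether reaches C2 productively (addition at C4 is reversible and leads nowhere), the C4 oxygen is capped as the bulky silyl ether from the start so it cannot become the pyran oxygen, and a tertiary alcohol is silylated only slowly by this reagent.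

Step 6
Reactants: 14 methyl 2-[2,2-dimethyl-5-(triisopropylsilyloxy)-2H-chromen-8-yl]acetate
Product: 15 2-[2,2-dimethyl-5-(triisopropylsilyloxy)-2H-chromen-8-yl]acetic acid
Conditions: LiOH·H2O, THF/H2O, 0 °C to rt; cold dilute HCl to pH 4
Reagents that add atoms: lithium hydroxide, [Li+].[OH-]
Why: Saponification of the unhindered methyl ester should proceed at 0 °C while the hindered aryl silyl ether and the base-stable chromene are kept.

Step 7
Reactants: 15 2-[2,2-dimethyl-5-(triisopropylsilyloxy)-2H-chromen-8-yl]acetic acid; 16 (4R)-4-benzyl-1,3-oxazolidin-2-one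
Product: 18 (4R)-4-benzyl-3-{2-[2,2-dimethyl-5-(triisopropylsilyloxy)-2H-chromen-8-yl]acetyl}-1,3-oxazolidin-2-one, via mixed pivalic anhydride 17 (not isolated)
Conditions: t-BuCOCl, Et3N, THF, −20 °C; then 16, LiCl, −20 °C to rt
Reagents that add atoms: none
Why: N-acylation of the oxazolidinone through the mixed pivalic anhydride 17 should attach the Evans auxiliary under mild conditions that leave the silyl ether untouched.

Step 8
Reactants: 19 5-bromo-2,4-dihydroxybenzaldehyde
Product: 20 5-bromo-2-hydroxy-4-(triisopropylsilyloxy)benzaldehyde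
Conditions: iPr3SiCl (1.05 equiv), imidazole, CH2Cl2, 0 °C
Reagents that add atoms: chlorotriisopropylsilane, CC(C)[Si](Cl)(C(C)C)C(C)C
Why: Regioselective silylation should occur at the 4-hydroxyl, which is more acidic (para to the formyl group) and is not tied up in the hydrogen bond that deactivates the 2-hydroxyl.

Step 9
Reactants: 20 5-bromo-2-hydroxy-4-(triisopropylsilyloxy)benzaldehyde; 21 tributyl(3-methylbut-2-en-1-yl)stannane
Product: 22 2-hydroxy-5-(3-methylbut-2-en-1-yl)-4-(triisopropylsilyloxy)benzaldehyde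
Conditions: Pd(PPh3)4 (5 mol %), DMF, 90 °C
Reagents that add atoms: none
Why: Stille coupling of the aryl bromide should form the C–C bond at the less hindered CH2 terminus of the prenyl unit and give the linear prenyl arene at the position fixed by the bromine.

Step 10
Reactants: 22 2-hydroxy-5-(3-methylbut-2-en-1-yl)-4-(triisopropylsilyloxy)benzaldehyde
Product: 23 2-(allyloxy)-5-(3-methylbut-2-en-1-yl)-4-(triisopropylsilyloxy)benzaldehyde
Conditions: allyl bromide, K2CO3, acetone, 50 °C
Reagents that add atoms: allyl bromide, C=CCBr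
Why: Williamson etherification of the remaining phenol should give an allyl ether that can later be removed without touching the silyl ethers.

Step 11
Reactants: 23 2-(allyloxy)-5-(3-methylbut-2-en-1-yl)-4-(triisopropylsilyloxy)benzaldehyde
Product: 24 [2-(allyloxy)-5-(3-methylbut-2-en-1-yl)-4-(triisopropylsilyloxy)phenyl]methanol
Conditions: NaBH4, THF/MeOH, 0 °C
Reagents that add atoms: none
Why: Borohydride reduction of the aldehyde should give the benzyl alcohol and leave the alkenes and the silyl ether intact.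

Step 12
Reactants: 24 [2-(allyloxy)-5-(3-methylbut-2-en-1-yl)-4-(triisopropylsilyloxy)phenyl]methanol
Product: 25 1-(allyloxy)-2-(bromomethyl)-4-(3-methylbut-2-en-1-yl)-5-(triisopropylsilyloxy)benzene
Conditions: CBr4, PPh3, CH2Cl2, 0 °C; used at once without chromatography
Reagents that add atoms: tetrabromomethane, BrC(Br)(Br)Br
Why: The Appel reaction should convert the electron-rich benzyl alcohol into the bromide under neutral conditions that spare the prenyl group and the silyl ether.

Step 13
Reactants: 18 (4R)-4-benzyl-3-{2-[2,2-dimethyl-5-(triisopropylsilyloxy)-2H-chromen-8-yl]acetyl}-1,3-oxazolidin-2-one; 25 1-(allyloxy)-2-(bromomethyl)-4-(3-methylbut-2-en-1-yl)-5-(triisopropylsilyloxy)benzene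
Product: 27 (4R)-4-benzyl-3-{(2R)-3-[2-(allyloxy)-5-(3-methylbut-2-en-1-yl)-4-(triisopropylsilyloxy)phenyl]-2-[2,2-dimethyl-5-(triisopropylsilyloxy)-2H-chromen-8-yl]propanoyl}-1,3-oxazolidin-2-one, via sodium (Z)-enolate 26 (not isolated)
Conditions: NaN(SiMe3)2 (1.05 equiv), THF, −78 °C; then 25, −78 to −40 °C
Reagents that add atoms: none
Why: In this Evans asymmetric alkylation the chelated (Z)-enolate 26 should be attacked by the benzyl bromide on the face opposite the benzyl group of the (R)-auxiliary, which sets the new stereocentre as (R).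

Step 14
Reactants: 27 the alkylated imide
Product: 28 (2R)-3-[2-(allyloxy)-5-(3-methylbut-2-en-1-yl)-4-(triisopropylsilyloxy)phenyl]-2-[2,2-dimethyl-5-(triisopropylsilyloxy)-2H-chromen-8-yl]propan-1-ol
Conditions: LiBH4, MeOH (2 equiv), Et2O/THF, 0 °C
Reagents that add atoms: none
Why: Reductive cleavage of the N-acyl oxazolidinone with LiBH4 should give the primary alcohol without epimerising the α-aryl stereocentre and release the auxiliary for recovery.

Step 15
Reactants: 28 the allyl-protected primary alcohol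
Product: 29 2-{(2R)-2-[2,2-dimethyl-5-(triisopropylsilyloxy)-2H-chromen-8-yl]-3-hydroxypropyl}-4-(3-methylbut-2-en-1-yl)-5-(triisopropylsilyloxy)phenol
Conditions: Pd(PPh3)4 (5 mol %), morpholine, THF, rt
Reagents that add atoms: none
Why: Palladium-catalysed allyl transfer to morpholine (Tsuji–Trost deallylation) should free only the ortho phenol, since silyl ethers, the prenyl group and the chromene do not ionise under these conditions.

Step 16
Reactants: 29 the phenol–alcohol
Product: 30 (3R)-3-[2,2-dimethyl-5-(triisopropylsilyloxy)-2H-chromen-8-yl]-6-(3-methylbut-2-en-1-yl)-7-(triisopropylsilyloxy)chromane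
Conditions: PPh3, diisopropyl azodicarboxylate, THF (0.02 M), 0 °C to rt
Reagents that add atoms: none
Why: Intramolecular Mitsunobu etherification should close ring C by 6-exo-tet attack of the ortho phenol on the activated primary carbon, so the neighbouring stereocentre is not involved and the other two phenols stay silylated.

Step 17
Reactants: 30 the bis-silyl isoflavan
Product: 31 (3R)-3-(5-hydroxy-2,2-dimethyl-2H-chromen-8-yl)-6-(3-methylbut-2-en-1-yl)chroman-7-ol (target)
Conditions: Bu4NF (2.5 equiv), AcOH (2.5 equiv), THF, 0 °C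
Reagents that add atoms: none
Why: Buffered fluoride should cleave both aryl silyl ethers under conditions that leave the prenyl phenol, the chromene and the stereocentre unchanged.

**Compound list**

1 | maltol (3-hydroxy-2-methyl-4H-pyran-4-one) | CC1=C(O)C(=O)C=CO1 | starting material
2 | 2-methyl-4-oxo-4H-pyran-3-yl trifluoromethanesulfonate | CC1=C(OS(=O)(=O)C(F)(F)F)C(=O)C=CO1 | intermediate
3 | 2-methylbut-3-yn-2-ol | CC(C)(O)C#C | starting material
4 | 3-(3-hydroxy-3-methylbut-1-yn-1-yl)-2-methyl-4H-pyran-4-one | CC1=C(C#CC(C)(C)O)C(=O)C=CO1 | intermediate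
5 | methyl bromoacetate | COC(=O)CBr | starting material
6 | dilithium 2-methylidene-3-(3-methyl-3-oxidobut-1-yn-1-yl)-2H-pyran-4-olate (alkoxide/lateral dienolate) | [Li+].[Li+].C=C1OC=CC([O-])=C1C#CC(C)(C)[O-] | intermediate
7 | methyl 3-[3-(3-hydroxy-3-methylbut-1-yn-1-yl)-4-oxo-4H-pyran-2-yl]propanoate | COC(=O)CCC1=C(C#CC(C)(C)O)C(=O)C=CO1 | intermediate
8 | methyl 3-{3-[(1Z)-3-hydroxy-3-methylbut-1-en-1-yl]-4-oxo-4H-pyran-2-yl}propanoate | COC(=O)CCC1=C(/C=C\C(C)(C)O)C(=O)C=CO1 | intermediate
9 | 3-[(1Z)-3-hydroxy-3-methylbut-1-en-1-yl]-2-(3-methoxy-3-oxopropyl)-4-(triisopropylsilyloxy)pyrylium trifluoromethanesulfonate | COC(=O)CCc1[o+]ccc(O[Si](C(C)C)(C(C)C)C(C)C)c1/C=C\C(C)(C)O.[O-]S(=O)(=O)C(F)(F)F | intermediate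
10 | methyl 3-[2,2-dimethyl-5-(triisopropylsilyloxy)-2H,8aH-pyrano[2,3-b]pyran-8a-yl]propanoate (racemic ketal) | COC(=O)CCC12OC=CC(O[Si](C(C)C)(C(C)C)C(C)C)=C1C=CC(C)(C)O2 | intermediate
11 | methyl 3-{2,2-dimethyl-5-[(1E)-3-oxo-1-(triisopropylsilyloxy)prop-1-en-1-yl]-2H-pyran-6-yl}propanoate (formyl group cis to the pyran carbon) | COC(=O)CCC1=C(/C(O[Si](C(C)C)(C(C)C)C(C)C)=C\C=O)C=CC(C)(C)O1 | intermediate
12 | methyl 3-{3-[1,3-bis(triisopropylsilyloxy)prop-2-en-1-ylidene]-6,6-dimethyl-3,6-dihydro-2H-pyran-2-ylidene}propanoate (central double bond with the silyloxyvinyl carbon cis to pyran C2; other geometries not fixed) | COC(=O)CC=C1OC(C)(C)C=C/C1=C(\O[Si](C(C)C)(C(C)C)C(C)C)C=CO[Si](C(C)C)(C(C)C)C(C)C | intermediate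
13 | methyl 2-[2,2-dimethyl-5,7-bis(triisopropylsilyloxy)-7,8-dihydro-2H-chromen-8-yl]acetate (racemic, relative configuration at C7/C8 immaterial) | COC(=O)CC1C(O[Si](C(C)C)(C(C)C)C(C)C)C=C(O[Si](C(C)C)(C(C)C)C(C)C)C2=C1OC(C)(C)C=C2 | intermediate
14 | methyl 2-[2,2-dimethyl-5-(triisopropylsilyloxy)-2H-chromen-8-yl]acetate | COC(=O)Cc1ccc(O[Si](C(C)C)(C(C)C)C(C)C)c2c1OC(C)(C)C=C2 | intermediate
15 | 2-[2,2-dimethyl-5-(triisopropylsilyloxy)-2H-chromen-8-yl]acetic acid | OC(=O)Cc1ccc(O[Si](C(C)C)(C(C)C)C(C)C)c2c1OC(C)(C)C=C2 | intermediate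
16 | (4R)-4-benzyl-1,3-oxazolidin-2-one | O=C1N[C@H](Cc2ccccc2)CO1 | starting material
17 | 2-[2,2-dimethyl-5-(triisopropylsilyloxy)-2H-chromen-8-yl]acetic pivalic anhydride | CC(C)(C)C(=O)OC(=O)Cc1ccc(O[Si](C(C)C)(C(C)C)C(C)C)c2c1OC(C)(C)C=C2 | intermediate
18 | (4R)-4-benzyl-3-{2-[2,2-dimethyl-5-(triisopropylsilyloxy)-2H-chromen-8-yl]acetyl}-1,3-oxazolidin-2-one | O=C(Cc1ccc(O[Si](C(C)C)(C(C)C)C(C)C)c2c1OC(C)(C)C=C2)N1[C@H](Cc2ccccc2)COC1=O | intermediate
19 | 5-bromo-2,4-dihydroxybenzaldehyde | O=Cc1cc(Br)c(O)cc1O | starting material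
20 | 5-bromo-2-hydroxy-4-(triisopropylsilyloxy)benzaldehyde | O=Cc1cc(Br)c(O[Si](C(C)C)(C(C)C)C(C)C)cc1O | intermediate
21 | tributyl(3-methylbut-2-en-1-yl)stannane | CCCC[Sn](CCCC)(CCCC)CC=C(C)C | starting material
22 | 2-hydroxy-5-(3-methylbut-2-en-1-yl)-4-(triisopropylsilyloxy)benzaldehyde | O=Cc1cc(CC=C(C)C)c(O[Si](C(C)C)(C(C)C)C(C)C)cc1O | intermediate
23 | 2-(allyloxy)-5-(3-methylbut-2-en-1-yl)-4-(triisopropylsilyloxy)benzaldehyde | O=Cc1cc(CC=C(C)C)c(O[Si](C(C)C)(C(C)C)C(C)C)cc1OCC=C | intermediate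
24 | [2-(allyloxy)-5-(3-methylbut-2-en-1-yl)-4-(triisopropylsilyloxy)phenyl]methanol | OCc1cc(CC=C(C)C)c(O[Si](C(C)C)(C(C)C)C(C)C)cc1OCC=C | intermediate
25 | 1-(allyloxy)-2-(bromomethyl)-4-(3-methylbut-2-en-1-yl)-5-(triisopropylsilyloxy)benzene | BrCc1cc(CC=C(C)C)c(O[Si](C(C)C)(C(C)C)C(C)C)cc1OCC=C | intermediate
26 | sodium (Z)-enolate of 18 | [Na+].[O-]/C(=C\c1ccc(O[Si](C(C)C)(C(C)C)C(C)C)c2c1OC(C)(C)C=C2)N1[C@H](Cc2ccccc2)COC1=O | intermediate
27 | (4R)-4-benzyl-3-{(2R)-3-[2-(allyloxy)-5-(3-methylbut-2-en-1-yl)-4-(triisopropylsilyloxy)phenyl]-2-[2,2-dimethyl-5-(triisopropylsilyloxy)-2H-chromen-8-yl]propanoyl}-1,3-oxazolidin-2-one | O=C(N1[C@H](Cc2ccccc2)COC1=O)[C@@H](c1ccc(O[Si](C(C)C)(C(C)C)C(C)C)c2c1OC(C)(C)C=C2)Cc1cc(CC=C(C)C)c(O[Si](C(C)C)(C(C)C)C(C)C)cc1OCC=C | intermediate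
28 | (2R)-3-[2-(allyloxy)-5-(3-methylbut-2-en-1-yl)-4-(triisopropylsilyloxy)phenyl]-2-[2,2-dimethyl-5-(triisopropylsilyloxy)-2H-chromen-8-yl]propan-1-ol | OC[C@@H](c1ccc(O[Si](C(C)C)(C(C)C)C(C)C)c2c1OC(C)(C)C=C2)Cc1cc(CC=C(C)C)c(O[Si](C(C)C)(C(C)C)C(C)C)cc1OCC=C | intermediate
29 | 2-{(2R)-2-[2,2-dimethyl-5-(triisopropylsilyloxy)-2H-chromen-8-yl]-3-hydroxypropyl}-4-(3-methylbut-2-en-1-yl)-5-(triisopropylsilyloxy)phenol | OC[C@@H](c1ccc(O[Si](C(C)C)(C(C)C)C(C)C)c2c1OC(C)(C)C=C2)Cc1cc(CC=C(C)C)c(O[Si](C(C)C)(C(C)C)C(C)C)cc1O | intermediate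
30 | (3R)-3-[2,2-dimethyl-5-(triisopropylsilyloxy)-2H-chromen-8-yl]-6-(3-methylbut-2-en-1-yl)-7-(triisopropylsilyloxy)chromane | CC(C)=CCc1cc2c(cc1O[Si](C(C)C)(C(C)C)C(C)C)OC[C@@H](c1ccc(O[Si](C(C)C)(C(C)C)C(C)C)c3c1OC(C)(C)C=C3)C2 | intermediate
31 | (3R)-3-(5-hydroxy-2,2-dimethyl-2H-chromen-8-yl)-6-(3-methylbut-2-en-1-yl)chroman-7-ol | CC(C)=CCc1cc2c(cc1O)OC[C@@H](c1ccc(O)c3c1OC(C)(C)C=C3)C2 | target

**Step count and risks**

Total step count: 17. Longest linear sequence: 12 steps (steps 1 to 7, then 13 to 17); the ring-A branch (steps 8 to 12) joins at step 13.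

Steps most likely to fail:

1. Step 5 (key step). The cascade may stall after the pyranone ring has opened, with the dienal failing to enolise and close the carbocycle. The tertiary allylic alcohol may also ionise or be silylated before it adds, so that no chromene forms. The fallback is the known aryl propargyl ether route, which sets out from compound 3 and comes back at compound 14.
 - Purchased methyl 2-(2,4-dihydroxyphenyl)acetate (COC(=O)Cc1ccc(O)cc1O) is silylated at its less hindered 4-hydroxyl (iPr3SiCl, imidazole) to give methyl 2-[2-hydroxy-4-(triisopropylsilyloxy)phenyl]acetate F1.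
 - Compound 3 is converted in the flask (trifluoroacetic anhydride, DBU, MeCN, 0 °C) into 2-methylbut-3-yn-2-yl trifluoroacetate F2.
 - F2 O-alkylates F1 under CuCl2 catalysis to give methyl 2-[2-(2-methylbut-3-yn-2-yloxy)-4-(triisopropylsilyloxy)phenyl]acetate F3.
 - Heating F3 in N,N-diethylaniline at about 150 °C should bring about the aromatic propargyl Claisen rearrangement into the only free ortho position, followed by hydrogen shift and oxa-6π closure, to give 14.

2. Step 3. Proton transfer between the dianion and the product, addition of the dienolate to the alkynyl pyranone of a second molecule, or O-alkylation of the alkoxide may consume the material. The fallback alkylates before the alkyne and the free alcohol are present; it sets out from compound 1 and comes back at compound 7.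
 - Maltol is benzylated (benzyl bromide, K2CO3) to 3-(benzyloxy)-2-methyl-4H-pyran-4-one F4.
 - Its lateral lithium dienolate (LiN(SiMe3)2, −78 °C) is alkylated with compound 5 to methyl 3-[3-(benzyloxy)-4-oxo-4H-pyran-2-yl]propanoate F5.
 - Hydrogenolysis (H2, Pd/C) gives methyl 3-(3-hydroxy-4-oxo-4H-pyran-2-yl)propanoate F6.
 - Tf2O/pyridine gives methyl 3-[4-oxo-3-(trifluoromethylsulfonyloxy)-4H-pyran-2-yl]propanoate F7.
 - Sonogashira coupling of F7 with compound 3 (PdCl2(PPh3)2, CuI, Et3N) gives 7.

3. Step 9. The prenyl group may be transferred with allylic transposition (reverse-prenyl isomer), the stannane may be protonated by the free phenol, or oxidative addition next to the bulky silyl ether may be slow. The fallback avoids an unsymmetrical allyl metal; it sets out from compound 20 and comes back at compound 22.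
 - Suzuki coupling of 20 with allylboronic acid pinacol ester (PdCl2(dppf), K3PO4, dioxane/H2O) gives 5-allyl-2-hydroxy-4-(triisopropylsilyloxy)benzaldehyde F8.
 - Cross-metathesis of F8 with excess 2-methylbut-2-ene (second-generation Grubbs catalyst, CH2Cl2, 40 °C) should give 22.

Further compounds
F1 | step 5 | methyl 2-[2-hydroxy-4-(triisopropylsilyloxy)phenyl]acetate | COC(=O)Cc1ccc(O[Si](C(C)C)(C(C)C)C(C)C)cc1O
F2 | step 5 | 2-methylbut-3-yn-2-yl trifluoroacetate | CC(C)(OC(=O)C(F)(F)F)C#C
F3 | step 5 | methyl 2-[2-(2-methylbut-3-yn-2-yloxy)-4-(triisopropylsilyloxy)phenyl]acetate | COC(=O)Cc1ccc(O[Si](C(C)C)(C(C)C)C(C)C)cc1OC(C)(C)C#C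
F4 | step 3 | 3-(benzyloxy)-2-methyl-4H-pyran-4-one | CC1=C(OCc2ccccc2)C(=O)C=CO1
F5 | step 3 | methyl 3-[3-(benzyloxy)-4-oxo-4H-pyran-2-yl]propanoate | COC(=O)CCC1=C(OCc2ccccc2)C(=O)C=CO1
F6 | step 3 | methyl 3-(3-hydroxy-4-oxo-4H-pyran-2-yl)propanoate | COC(=O)CCC1=C(O)C(=O)C=CO1
F7 | step 3 | methyl 3-[4-oxo-3-(trifluoromethylsulfonyloxy)-4H-pyran-2-yl]propanoate | COC(=O)CCC1=C(OS(=O)(=O)C(F)(F)F)C(=O)C=CO1
F8 | step 9 | 5-allyl-2-hydroxy-4-(triisopropylsilyloxy)benzaldehyde | O=Cc1cc(CC=C)c(O[Si](C(C)C)(C(C)C)C(C)C)cc1O
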